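**Conventions.** Atom labels C1–C10 are those of the target skeleton and are kept for every intermediate. Ring A is the cyclopentane C1–C2–C3–C4–C5; ring B is the cycloheptane C1–C10–C9–C8–C7–C6–C5. In the decalin intermediates, ring P is C1–C2–C3–C4–C5–C6 and ring Q is C1–C10–C9–C8–C7–C6. β denotes the face of the C1 methyl group, α the opposite face. Compound numbers 1–24 are fixed in the compound list after the steps and used throughout.

## Analysis of the target

The target is a trans-fused bicyclo[5.3.0]decane (hydroazulene) with configuration (1R,4R,5S,6S,8S,9S) in the numbering used here. The six stereocentres are the quaternary C1 (methyl), the tertiary carbinol C4 (isopropyl), the ring-fusion methine C5, the acylated carbinol C6, the tertiary carbinol C8 (methyl) and the secondary carbinol C9. The C1 methyl, the C4 hydroxyl and the C8 hydroxyl lie on the β face; H5, the C6 ester oxygen and the C9 hydroxyl lie on the α face. The ring fusion is therefore trans, the 4,6-dioxygen pattern is anti and the 8,9-diol is trans. Sensitive groups are two tertiary alcohols (dehydration, and in any C6 ketone stage retro-aldol through C4–O), an aryl ester next to a free phenol (base), and a vicinal diol. The difficulty is the quaternary C1 beside a trans ring fusion in a seven-membered ring. In addition, C6 sits two bonds from the oxygenated C4, so every C6 carbonyl intermediate is a β-oxy ketone that can eliminate or cleave unless its enolate chemistry is regiodefined. For the same reason a C8 carbonyl conjugated through C6=C7 is avoided altogether, since C4–O would then be a vinylogous β-leaving group. The strategy rests on the C6 oxygen lying next to ring-fusion carbon C5. A C6 carbinol in a cis-decalin (rings P and Q), with a leaving group on C5, can push the C1–C6 bond over to C5, contracting ring P to ring A and expanding ring Q to ring B in one stereospecific shift.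

## Retrosynthetic reasoning

**24 ⇐ 23.** Only the phenol protecting group is removed. A benzyl ether is chosen because its hydrogenolysis is neutral and the molecule has no olefin left at that point.

**23 ⇐ 22.** The C8–O bond is cut. The trans-8β,9α-diol is the product of hydrolytic opening of the 8α,9α-epoxide at the tertiary carbon with inversion. One facial choice at the olefin thus fixes both C8 and C9, and the ester is already in place so the two secondary alcohols never need to be told apart.

**22 ⇐ 20 + 21.** The ester C–O bond at C6 is cut. Acylation is placed before the epoxide opening because 20 has only one acylable hydroxyl (C6); C4–OH is tertiary.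

**20 ⇐ 19.** The epoxide oxygen is removed to the C8=C9 olefin. The α-oriented C6 hydroxyl of 19 is homoallylic to this olefin and can deliver the oxidant to the α face.

**19 ⇐ 18.** The C6–H bond is cut back to the ketone. The free β-hydroxyl on C4 can deliver hydride to the β face of C6, which gives the required 6α-alcohol, anti to C4–OH.

**18 ⇐ 16 (key disconnection).** C1–C5 is cut and C1–C6 is re-formed, which turns rings A and B back into the six-membered rings P and Q of cis-decalin 16. This is done here and not by an end-to-end closure of the seven-membered ring because a decalin is far easier to assemble with stereocontrol. The forward 1,2-shift is stereospecific (inversion at C5, retention at C1), so the trans fusion follows from the all-cis 4,5,6-oxygen pattern of 16. The forward reaction must make C1, and not C3, C7 or isopropyl, migrate.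

**16 ⇐ 15 ⇐ 13.** The C5–O and C6–O bonds are cut to the C5=C6 olefin of allylic alcohol 13. One hydroxyl-directed syn-dihydroxylation sets C5 and C6 cis to the C4 hydroxyl, and only the secondary C5 hydroxyl can be sulfonylated.

**13 ⇐ 12 ⇐ 11.** Ring Q is opened at C8=C9 (ring-closing metathesis in the forward sense). This brings in the C8 methyl and the C8=C9 olefin that the end game needs, so ring Q never carries a carbonyl. The forward reaction has to leave the hindered C5=C6 bond alone.

**11 ⇐ 9 + 10.** The C6–C7 bond is cut to the C6 enol triflate 9 and the methallyl stannane 10. The C5=C6 olefin is thereby born directly from the C6 ketone in the position needed for the dihydroxylation, with no conjugated enone on the way.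

**9 ⇐ 8 ⇐ 6 + 7.** The C1–C10 bond is cut. The quaternary centre comes from allylation of the regiodefined tetrasubstituted enolate released from enol silane 6. This enolate (C6=C1) cannot expel the C4 oxygen, which the isomeric C5 enolate could. The forward reaction must add allyl to the face of C1 anti to the axial C4 oxygen, so that the methyl ends cis to C4–O.

**6 ⇐ 5 ⇐ 4 ⇐ 2 ⇐ 1.** These are oxidation-level changes from (S)-terpinen-4-ol 1: silylation, anti-Markovnikov hydration of the C1=C6 olefin and oxidation give the C6 ketone. The chiral pool supplies C4, and every other stereocentre is set relative to it.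

## Alternatives that were turned down

**Alternative 1:** Ring B is disconnected at C1–C10 and at C6–C7/C6–C8. In the forward sense the Fischer carbene complex pentacarbonyl[methoxy(cyclopentenyl)carbene]chromium A2, which carries ring A, would cyclopropanate the methyl-bearing double bond of isoprene A3. The resulting cis-divinylcyclopropane would undergo Cope rearrangement to the hydroazulene diene A1 (C5=C6 methyl enol ether, C8=C9 olefin).
- For it: it is convergent, it puts the C8 methyl and the C8=C9 olefin in place in the ring-forming step, and it reaches the bicyclic core in fewer operations than the chosen route. On step economy to the core it is stronger.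
- Against it: alkenyl carbene complexes of this kind are also good dienophiles, so a (4+2) adduct with A3 competes. Cyclopropanation has to choose the more substituted double bond of A3 and the cis-divinyl isomer. The Cope step must create the quaternary C1 from a tetrasubstituted olefin terminus through a boat transition state, with facial control only from the remote C4 centre. C5 becomes sp2 in A1, so the trans ring fusion still has to be set later by a protonation of uncertain sense. Ring A with its C4 carbinol needs its own asymmetric synthesis, and chromium is stoichiometric.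
- Comparison: the chosen route is longer but takes C4 from the chiral pool and fixes C1 and C5 by a stereospecific shift.

**Alternative 2:** Ring A is disconnected at C1–C2 and C4–C5. The zinc homoenolate obtained by opening 1-isopropylcyclopropanol A6 would add, under copper catalysis with a chiral phosphoramidite, to the methyl-bearing β-carbon of 3,6-dimethylcyclohepta-2,6-dienone A5. The enol silane so formed would then close onto the isopropyl ketone in a Lewis-acid aldol to give the hydroazulenone A4 (C4 carbinol, C7=C8 enone).
- For it: it is the shortest route on paper, catalytic in metal and catalytically asymmetric. On step count it is clearly stronger.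
- Against it: enantioselective conjugate addition of a weakly nucleophilic functionalised zinc homoenolate to a β,β-disubstituted cycloheptadienone, creating a quaternary centre, is not a secured reaction type. The aldol onto a hindered isopropyl ketone must set C4 and C5 relative to C1 without a clear controlling element and can revert. A4 carries its olefin at C7=C8 in conjugation, so the C8/C9 diol still needs a deconjugation.
- Comparison: the chosen route puts no stereocentre on an unprecedented step and delivers the olefin at C8=C9 directly.

**Alternative 3:** Both rings are disconnected at once, at C1–C5 and C7–C8. The acyclic chloromethyl ketone A8, ionised by a lithium salt and a tertiary amine to the C5–C6–C7 oxyallyl cation, would add across its tethered silyloxydiene in an intramolecular (4+3) cycloaddition to give the hydroazulenone A7 (C9 silyl enol ether, C8 methyl).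
- For it: it builds both rings and up to three stereocentres in one step, and C9 arrives oxidised. In convergence it is stronger than the chosen route.
- Against it: the diene is fully substituted at the terminus that becomes C1. An oxyallyl cation without stabilising α-substituents is short-lived and prone to proton loss. Cis/trans fusion and facial selectivity would have to come from the C4 centre in a flexible three-atom tether. C8 is formed as a C–H centre that must later be hydroxylated with control. A8 itself needs a stereodefined diene and an asymmetric entry to C4.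
- Comparison: the chosen route answers with a rigid bicyclic precursor whose conformation dictates the outcome of the ring-forming step.

Key step: step 12

Remark on the chemistry: commercial (S)-(+)-terpinen-4-ol is taken as enantiomerically pure; material of lower purity would be enriched before use.

## Route

Step 1
Reactants: 1 (S)-terpinen-4-ol
Product: 2 (S)-terpinen-4-ol triethylsilyl ether
Conditions: Et3SiOTf, 2,6-lutidine, CH2Cl2, 0 °C to rt
Reagents that add atoms: triethylsilyl triflate, CC[Si](CC)(CC)OS(=O)(=O)C(F)(F)F
Why: Silylation of a hindered tertiary alcohol needs the silyl triflate; the ether keeps the C4 oxygen from acting as an alkoxide (retro-aldol) or proton source once C6 is a ketone, and the stereocentre is untouched.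

Step 2
Reactants: 2 (S)-terpinen-4-ol triethylsilyl ether
Product: 4 5-isopropyl-2-methyl-5-(triethylsilyloxy)cyclohexan-1-ol (hydroxyl on C6; C1 methyl trans to it; both syn adducts), via C6 alkylborane 3 (not isolated)
Conditions: BH3·THF, THF, 0 °C to rt; then aq. NaOH, H2O2, 0 °C to rt
Reagents that add atoms: hydrogen peroxide, OO
Why: Brown hydroboration–oxidation places boron, then oxygen, on the less substituted olefin carbon C6 by syn addition and oxidation with retention; the C1/C6 diastereomer mixture is immaterial because both centres are flattened in steps 3 and 4.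

Step 3
Reactants: 4 5-isopropyl-2-methyl-5-(triethylsilyloxy)cyclohexan-1-ol
Product: 5 (5S)-5-isopropyl-2-methyl-5-(triethylsilyloxy)cyclohexan-1-one (C6 ketone, C1 epimers)
Conditions: Pr4N[RuO4] (5 mol%), N-methylmorpholine N-oxide, 4 Å molecular sieves, CH2Cl2, rt
Reagents that add atoms: none
Why: Ley–Griffith oxidation of the secondary alcohol under neutral conditions, which a β-silyloxy ketone tolerates.

Step 4
Reactants: 5 (5S)-5-isopropyl-2-methyl-5-(triethylsilyloxy)cyclohexan-1-one
Product: 6 (S)-triethyl{[1-isopropyl-4-methyl-3-(trimethylsilyloxy)cyclohex-3-en-1-yl]oxy}silane (C6–OSiMe3, C6=C1)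
Conditions: Me3SiCl, NaI, Et3N, MeCN, rt to 40 °C
Reagents that add atoms: chlorotrimethylsilane, C[Si](C)(C)Cl
Why: Enol silane formation under equilibrating conditions (iodotrimethylsilane made in situ) favours the tetrasubstituted C6=C1 isomer, the more so as the other α-carbon C5 adjoins the fully substituted C4; no free enolate is formed, so the C4 silyloxy group cannot be eliminated, and both C1 epimers converge.

Step 5
Reactants: 6 the C6=C1 trimethylsilyl enol ether; 7 diallyl carbonate
Product: 8 (2R,5S)-2-allyl-5-isopropyl-2-methyl-5-(triethylsilyloxy)cyclohexan-1-one (C1 quaternary; allyl cis to isopropyl, methyl cis to the C4 oxygen)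
Conditions: Pd2(dba)3 (2.5 mol%), (R)-t-Bu-PHOX (6 mol%), Bu4N[Ph3SiF2] (35 mol%), THF, 25 °C
Reagents that add atoms: diallyl carbonate (7), C=CCOC(=O)OCC=C
Why: Tsuji allylation in its fluoride-triggered enol-silane form: the enolate is released regiodefined at C1 in an aprotic medium and allylated within a palladium allyl enolate, so it never equilibrates to the C5 enolate that could expel the C4 oxygen. Allyl enters C1 axially on the face anti to the axial C4 silyloxy group (chair-like transition state with isopropyl equatorial), and the ligand enantiomer that gives (R)-2-allyl-2-methyl ketones reinforces this substrate bias.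

Step 6
Reactants: 8 (2R,5S)-2-allyl-5-isopropyl-2-methyl-5-(triethylsilyloxy)cyclohexan-1-one
Product: 9 6-allyl-3-isopropyl-6-methyl-3-(triethylsilyloxy)cyclohex-1-en-1-yl triflate (C6–OTf, C5=C6; C1 and C4 as in 8)
Conditions: LiN(SiMe3)2, THF, −78 °C, 20 min; then Comins' reagent, −78 °C
Reagents that add atoms: Comins' reagent, O=S(=O)(N(c1ccc(Cl)cn1)S(=O)(=O)C(F)(F)F)C(F)(F)F
Why: With C1 quaternary, C5 is the only enolisable position, so enol triflate formation is regiospecific; the lithium enolate is trapped at −78 °C by the fast-reacting pyridyl triflimide before it can lose the β-silyloxy group.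

Step 7
Reactants: 9 the C6 enol triflate; 10 tributyl(2-methylallyl)stannane
Product: 11 triethyl{[4-allyl-1-isopropyl-4-methyl-3-(2-methylallyl)cyclohex-2-en-1-yl]oxy}silane (C5=C6; methallyl on C6, allyl on C1)
Conditions: Pd(PPh3)4 (5 mol%), LiCl, THF, 65 °C
Reagents that add atoms: tributyl(2-methylallyl)stannane (10), CCCC[Sn](CCCC)(CCCC)CC(C)=C
Why: Stille coupling of an enol triflate flanked by a quaternary carbon (as in steroidal 17-enol triflates): zerovalent palladium inserts into the C6–O bond, chloride assists transmetalation, and the symmetrical 2-methylallyl group cannot transpose. C7, C8 and the C8 methyl are attached while the olefin is fixed at C5=C6 with no carbonyl in conjugation.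

Step 8
Reactants: 11 the allyl/methallyl triene
Product: 12 4β-(triethylsilyloxy)-4α-isopropyl-1β,8-dimethylbicyclo[4.4.0]deca-5,8-diene
Conditions: second-generation Grubbs catalyst (H2IMes)(PCy3)Cl2Ru=CHPh (5 mol%), CH2Cl2 (5 mM), 40 °C
Reagents that add atoms: none
Why: Ring-closing metathesis between the monosubstituted allyl and the 1,1-disubstituted methallyl olefin closes six-membered ring Q and leaves the trisubstituted C8=C9 bond bearing the C8 methyl; the C5=C6 bond, flanked by two fully substituted carbons, does not engage.

Step 9
Reactants: 12 the silyl-protected bicyclic diene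
Product: 13 4α-isopropyl-1β,8-dimethylbicyclo[4.4.0]deca-5,8-dien-4β-ol
Conditions: Bu4NF, THF, 0 to 40 °C
Reagents that add atoms: none
Why: Fluoride cleaves the tertiary silyl ether under non-acidic conditions, which the tertiary allylic alcohol requires.

Step 10
Reactants: 13 4α-isopropyl-1β,8-dimethylbicyclo[4.4.0]deca-5,8-dien-4β-ol
Product: 15 cis-fused 4α-isopropyl-1β,8-dimethylbicyclo[4.4.0]dec-8-ene-4β,5β,6β-triol, via osmate ester 14 (not isolated)
Conditions: OsO4 (1.05 equiv), TMEDA (1.1 equiv), CH2Cl2, −78 °C; then aq. Na2SO3, THF, 60 °C
Reagents that add atoms: osmium tetroxide, O=[Os](=O)(=O)=O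
Why: Donohoe directed dihydroxylation: the OsO4·TMEDA complex accepts a hydrogen bond from the pseudoaxial C4 hydroxyl and adds syn to the allylic C5=C6 bond on that same β face, which is the open face because ring Q hangs below ring P. This sets C5 and C6 in one step, all-cis with C4–OH. The remote C8=C9 bond has no donor and is not reached by one equivalent at −78 °C.

Step 11
Reactants: 15 the 4β,5β,6β-triol
Product: 16 cis-fused 4β,6β-dihydroxy-4α-isopropyl-1β,8-dimethylbicyclo[4.4.0]dec-8-en-5β-yl methanesulfonate
Conditions: MsCl, Et3N, CH2Cl2, −20 to 0 °C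
Reagents that add atoms: methanesulfonyl chloride, CS(=O)(=O)Cl
Why: Sulfene mesylation takes the only secondary hydroxyl even in a hindered setting and leaves both tertiary ones free; since both neighbours are cis to the new mesylate, no epoxide can close.

Step 12
Reactants: 16 the cis-decalin 4,5,6-triol 5-mesylate
Product: 18 trans-fused (5α-H) 4β-hydroxy-4α-isopropyl-1β,8-dimethylbicyclo[5.3.0]dec-8-en-6-one, via bis(diethylaluminium) alkoxide 17 (not isolated)
Conditions: Et3Al (3.5 equiv), CH2Cl2, −78 to −20 °C; aq. potassium sodium tartrate (KNaC4H4O6)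
Reagents that add atoms: none
Why: Et3Al turns both tertiary hydroxyls into diethylaluminium alkoxides and its Lewis-acidic aluminium pulls on the mesylate; the C6 alkoxide then pushes while the C1–C6 bond shifts to C5 in a concerted, suprafacial 1,2-migration. That bond is antiperiplanar to the equatorial C5–O bond in the ring-P chair that keeps isopropyl equatorial. This is the organoaluminium-promoted semipinacol rearrangement of a 2-sulfonyloxy alcohol (Tsuchihashi–Suzuki reaction), the reaction type by which decalin-1,9-diol monosulfonates are turned into hydroazulenones. Ring A arises by contraction of ring P (C1 moves from C6 to C5) and ring B by the matching expansion of ring Q (C5 is inserted between C1 and C6); neither ring is closed end to end. C5 is the only new stereocentre: C1 enters anti to the leaving group, so C5 is inverted and H5 ends trans to the C1 methyl, while C1 migrates with retention. The step needs the ring bond and not C7 or isopropyl to migrate, which holds because the chair with an axial mesylate would put isopropyl and C7 syn-diaxial. It also needs C1 to migrate in preference to C3, whose bond to C4 is likewise antiperiplanar and could be pushed by the C4 alkoxide; here the fully substituted C1 is by far the better migrating group than the CH2 carbon C3. The C8=C9 olefin is inert to Et3Al at this temperature, and the product, a β-hydroxy and β,γ-unsaturated ketone, is carried on without storage.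

Step 13
Reactants: 18 the hydroazulen-6-one
Product: 19 trans-fused (5α-H) 4α-isopropyl-1β,8-dimethylbicyclo[5.3.0]dec-8-ene-4β,6α-diol
Conditions: Me4NBH(OAc)3, MeCN/AcOH (1:1), −30 to −20 °C
Reagents that add atoms: none
Why: Saksena–Evans reduction: the C4 hydroxyl exchanges onto boron and delivers hydride through a six-membered transition state to the C6 carbonyl face that looks toward it (β), so the new hydroxyl is α, anti to C4–OH; the cold, weakly acidic medium is expected to leave the β,γ-olefin in place.

Step 14
Reactants: 19 the 4β,6α-diol
Product: 20 8α,9α-epoxy-4α-isopropyl-1β,8β-dimethylbicyclo[5.3.0]decane-4β,6α-diol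
Conditions: VO(acac)2 (5 mol%), t-BuOOH, CH2Cl2, 0 °C to rt
Reagents that add atoms: tert-butyl hydroperoxide, CC(C)(C)OO
Why: Hydroxyl-directed vanadium-catalysed epoxidation: the homoallylic 6α-hydroxyl binds the vanadium peroxide and delivers oxygen to the C8=C9 bond on its own α face, which sets C8 and C9.

Step 15
Reactants: 20 the 8α,9α-epoxy diol; 21 4-(benzyloxy)benzoic acid
Product: 22 8α,9α-epoxy-4β-hydroxy-4α-isopropyl-1β,8β-dimethylbicyclo[5.3.0]decan-6α-yl 4-(benzyloxy)benzoate
Conditions: EDC·HCl, DMAP, CH2Cl2, rt
Reagents that add atoms: 4-(benzyloxy)benzoic acid (21), O=C(O)c1ccc(OCc2ccccc2)cc1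
Why: Steglich esterification acylates the only secondary hydroxyl; the tertiary C4 hydroxyl and the epoxide are untouched under these near-neutral conditions.

Step 16
Reactants: 22 the epoxy ester
Product: 23 4β,8β,9α-trihydroxy-4α-isopropyl-1β,8α-dimethylbicyclo[5.3.0]decan-6α-yl 4-(benzyloxy)benzoate
Conditions: HClO4 (0.1 equiv), THF/H2O (3:1), 0 °C to rt
Reagents that add atoms: water, O
Why: Acid-catalysed epoxide hydrolysis: water attacks the protonated epoxide at the tertiary carbon C8 from the β face with inversion, while the C9–O bond is kept, giving the trans-8β,9α-diol; the α-oriented ester cannot reach the β face of C8, so no acyl participation is expected.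

Step 17
Reactants: 23 the benzyl-protected ester
Product: 24 4β,8β,9α-trihydroxy-4α-isopropyl-1β,8α-dimethylbicyclo[5.3.0]decan-6α-yl 4-hydroxybenzoate, (1R,4R,5S,6S,8S,9S), the target
Conditions: H2 (1 atm), palladium on carbon (Pd/C, 10%), EtOAc, rt
Reagents that add atoms: none
Why: Hydrogenolysis of the benzyl aryl ether under neutral conditions; no olefin remains and the aryl ester and the alcohols are inert.

## Compound list

1 | (S)-terpinen-4-ol [(S)-1-isopropyl-4-methylcyclohex-3-en-1-ol] | CC(C)[C@]1(O)CCC(C)=CC1 | starting material
2 | (S)-terpinen-4-ol triethylsilyl ether | CC(C)[C@]1(O[Si](CC)(CC)CC)CCC(C)=CC1 | intermediate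
3 | C6 alkylborane of 2 (boron on C6, hydrogen on C1, syn; drawn as the monoalkylborane; both syn adducts) | CC(C)[C@]1(O[Si](CC)(CC)CC)CCC(C)C(B)C1 | intermediate
4 | 5-isopropyl-2-methyl-5-(triethylsilyloxy)cyclohexan-1-ol (C4 as in 2; C1/C6 diastereomers) | CC(C)[C@]1(O[Si](CC)(CC)CC)CCC(C)C(O)C1 | intermediate
5 | (5S)-5-isopropyl-2-methyl-5-(triethylsilyloxy)cyclohexan-1-one (C1 epimers) | CC(C)[C@]1(O[Si](CC)(CC)CC)CCC(C)C(=O)C1 | intermediate
6 | (S)-triethyl{[1-isopropyl-4-methyl-3-(trimethylsilyloxy)cyclohex-3-en-1-yl]oxy}silane | CC(C)[C@]1(O[Si](CC)(CC)CC)CCC(C)=C(O[Si](C)(C)C)C1 | intermediate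
7 | diallyl carbonate | C=CCOC(=O)OCC=C | starting material
8 | (2R,5S)-2-allyl-5-isopropyl-2-methyl-5-(triethylsilyloxy)cyclohexan-1-one | CC(C)[C@]1(O[Si](CC)(CC)CC)CC[C@](C)(CC=C)C(=O)C1 | intermediate
9 | 6-allyl-3-isopropyl-6-methyl-3-(triethylsilyloxy)cyclohex-1-en-1-yl triflate (C1, C4 as in 8) | CC(C)[C@]1(O[Si](CC)(CC)CC)CC[C@](C)(CC=C)C(OS(=O)(=O)C(F)(F)F)=C1 | intermediate
10 | tributyl(2-methylallyl)stannane | CCCC[Sn](CCCC)(CCCC)CC(C)=C | starting material
11 | triethyl{[4-allyl-1-isopropyl-4-methyl-3-(2-methylallyl)cyclohex-2-en-1-yl]oxy}silane (C1, C4 as in 8) | CC(C)[C@]1(O[Si](CC)(CC)CC)CC[C@](C)(CC=C)C(CC(C)=C)=C1 | intermediate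
12 | 4β-(triethylsilyloxy)-4α-isopropyl-1β,8-dimethylbicyclo[4.4.0]deca-5,8-diene | CC(C)[C@]1(O[Si](CC)(CC)CC)CC[C@]2(C)CC=C(C)CC2=C1 | intermediate
13 | 4α-isopropyl-1β,8-dimethylbicyclo[4.4.0]deca-5,8-dien-4β-ol | CC(C)[C@]1(O)CC[C@]2(C)CC=C(C)CC2=C1 | intermediate
14 | 5β,6β-osmate ester of 13 (hexavalent osmium glycolate, as its TMEDA chelate) | CC(C)[C@]1(O)CC[C@]2(C)CC=C(C)C[C@@]23O[Os](=O)(=O)O[C@@H]13.CN(C)CCN(C)C | intermediate
15 | cis-fused 4α-isopropyl-1β,8-dimethylbicyclo[4.4.0]dec-8-ene-4β,5β,6β-triol | CC(C)[C@]1(O)CC[C@]2(C)CC=C(C)C[C@]2(O)[C@H]1O | intermediate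
16 | cis-fused 4β,6β-dihydroxy-4α-isopropyl-1β,8-dimethylbicyclo[4.4.0]dec-8-en-5β-yl methanesulfonate | CC(C)[C@]1(O)CC[C@]2(C)CC=C(C)C[C@]2(O)[C@H]1OS(C)(=O)=O | intermediate
17 | bis(diethylaluminium) 4,6-dialkoxide of 16 | CC(C)[C@]1(O[Al](CC)CC)CC[C@]2(C)CC=C(C)C[C@]2(O[Al](CC)CC)[C@H]1OS(C)(=O)=O | intermediate
18 | trans-fused (5α-H) 4β-hydroxy-4α-isopropyl-1β,8-dimethylbicyclo[5.3.0]dec-8-en-6-one | CC(C)[C@]1(O)CC[C@]2(C)CC=C(C)CC(=O)[C@H]21 | intermediate
19 | trans-fused (5α-H) 4α-isopropyl-1β,8-dimethylbicyclo[5.3.0]dec-8-ene-4β,6α-diol | CC(C)[C@]1(O)CC[C@]2(C)CC=C(C)C[C@H](O)[C@H]21 | intermediate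
20 | 8α,9α-epoxy-4α-isopropyl-1β,8β-dimethylbicyclo[5.3.0]decane-4β,6α-diol | CC(C)[C@]1(O)CC[C@]2(C)C[C@@H]3O[C@]3(C)C[C@H](O)[C@H]21 | intermediate
21 | 4-(benzyloxy)benzoic acid | O=C(O)c1ccc(OCc2ccccc2)cc1 | starting material
22 | 8α,9α-epoxy-4β-hydroxy-4α-isopropyl-1β,8β-dimethylbicyclo[5.3.0]decan-6α-yl 4-(benzyloxy)benzoate | CC(C)[C@]1(O)CC[C@]2(C)C[C@@H]3O[C@]3(C)C[C@H](OC(=O)c4ccc(OCc5ccccc5)cc4)[C@H]21 | intermediate
23 | 4β,8β,9α-trihydroxy-4α-isopropyl-1β,8α-dimethylbicyclo[5.3.0]decan-6α-yl 4-(benzyloxy)benzoate | CC(C)[C@]1(O)CC[C@]2(C)C[C@H](O)[C@@](C)(O)C[C@H](OC(=O)c3ccc(OCc4ccccc4)cc3)[C@H]21 | intermediate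
24 | 4β,8β,9α-trihydroxy-4α-isopropyl-1β,8α-dimethylbicyclo[5.3.0]decan-6α-yl 4-hydroxybenzoate, (1R,4R,5S,6S,8S,9S) | CC(C)[C@]1(O)CC[C@]2(C)C[C@H](O)[C@@](C)(O)C[C@H](OC(=O)c3ccc(O)cc3)[C@H]21 | target

## Step count and least certain steps

Total step count: 17. Longest linear sequence: 17 steps, from 1 to 24.

**Step 12 (key step).** The most likely failure is migration of the wrong ring bond. The C4–C3 bond is as well aligned with the equatorial mesylate as the C1–C6 bond, and the C4 alkoxide could push C3 across, contracting ring P to an acylcyclopentane. A lesser risk is loss of the β-hydroxy ketone product by retro-aldol cleavage or ethyl transfer from aluminium. The fallback removes the second donor. It sets out from 13 and returns at 18.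
- The osmylation of step 10 is stopped at the TMEDA-chelated osmate ester 14, which is kept as such; O5 and O6 are masked in it and C4–OH is its only free hydroxyl.
- Et3SiOTf and 2,6-lutidine convert it into the C4 triethylsilyl ether of the osmate ester F1.
- Reductive cleavage with aqueous Na2SO3 gives the 4β-(triethylsilyloxy)-5β,6β-diol F2.
- Sulfene mesylation gives the C4-silylated C5 mesylate F3.
- Et3Al now finds a single alkoxide, on C6, and should give the 4β-(triethylsilyloxy)hydroazulen-6-one F4.
- HF·pyridine in THF releases 18.

**Step 5.** The likely failure is erosion of facial selectivity at the new quaternary C1, or proton transfer that moves the enolate to C5, from where the C4 silyloxy group is eliminated. The fallback replaces the enolate by a radical. It sets out from 6 and returns at 8. N-Bromosuccinimide in THF at −78 °C converts 6 into the α-bromo ketone F5 (bromine on C1). Keck allylation (allyltributylstannane, AIBN, benzene, 80 °C) then traps the planar C1 radical axially, anti to the axial C4 silyloxy group, to give 8.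

**Step 6.** The likely failure is β-elimination of the C4 silyloxy group from the C5 enolate, whose axial C4–O bond is aligned with the enolate π system; this would give the conjugated enone. The fallback avoids any enolate. It sets out from 8 and returns at 11. Hydrazine hydrate and Et3N in ethanol at 80 °C give the hydrazone F6. Barton's vinyl iodide synthesis (I2, tetramethylguanidine, THF) gives the C6 iodoalkene F7. The Stille coupling of step 7 with 10 then gives 11.

**Step 10.** The likely failure is loss of chemoselectivity, that is osmylation of the unhindered C8=C9 bond alongside or instead of the hydrogen-bond-directed addition to C5=C6. The fallback masks the ring-Q olefin. It sets out from 13 and returns at 15. One equivalent of pyridinium tribromide at −78 °C adds to the more accessible C8=C9 bond to give the 8,9-dibromide F8. OsO4·TMEDA as in step 10 gives the dibromo triol F9. Zinc in acetic acid/ethanol restores the olefin and gives 15.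

**Step 16.** The likely failure is that the tertiary, cation-like C8 centre of the protonated epoxide is not captured by water. It may instead lose a proton to an allylic alcohol, suffer a hydride shift to a C9 ketone, or be captured across the ring by the C4 hydroxyl. The fallback sets the C8 oxygen first and then opens a β-epoxide at the secondary carbon C9 by a purely bimolecular attack. It sets out from 19 and returns at 23.
- N-Bromosuccinimide in aqueous DME gives the bromohydrin F10 (C8–OH β, C9–Br α).
- K2CO3 in methanol closes the 8β,9β-epoxide F11.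
- Aqueous NaOH in DMSO at 80 °C opens it at C9 to the 4β,6α,8β,9α-tetraol F12.
- 2,2-Dimethoxypropane with pyridinium p-toluenesulfonate masks the only vicinal diol as the 8,9-acetonide F13.
- Steglich acylation with 21 gives the acetonide ester F14.
- Aqueous acetic acid removes the acetonide to give 23.

## Further compounds

F1 | step 12 | C4 triethylsilyl ether of osmate ester 14 (TMEDA chelate) | CC(C)[C@]1(O[Si](CC)(CC)CC)CC[C@]2(C)CC=C(C)C[C@@]23O[Os](=O)(=O)O[C@@H]13.CN(C)CCN(C)C
F2 | step 12 | cis-fused 4β-(triethylsilyloxy)-4α-isopropyl-1β,8-dimethylbicyclo[4.4.0]dec-8-ene-5β,6β-diol | CC(C)[C@]1(O[Si](CC)(CC)CC)CC[C@]2(C)CC=C(C)C[C@]2(O)[C@H]1O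
F3 | step 12 | cis-fused 6β-hydroxy-4β-(triethylsilyloxy)-4α-isopropyl-1β,8-dimethylbicyclo[4.4.0]dec-8-en-5β-yl methanesulfonate | CC(C)[C@]1(O[Si](CC)(CC)CC)CC[C@]2(C)CC=C(C)C[C@]2(O)[C@H]1OS(C)(=O)=O
F4 | step 12 | trans-fused (5α-H) 4β-(triethylsilyloxy)-4α-isopropyl-1β,8-dimethylbicyclo[5.3.0]dec-8-en-6-one | CC(C)[C@]1(O[Si](CC)(CC)CC)CC[C@]2(C)CC=C(C)CC(=O)[C@H]21
F5 | step 5 | (5S)-2-bromo-5-isopropyl-2-methyl-5-(triethylsilyloxy)cyclohexan-1-one (C1 epimers) | CC(C)[C@]1(O[Si](CC)(CC)CC)CCC(C)(Br)C(=O)C1
F6 | step 6 | hydrazone of ketone 8 | CC(C)[C@]1(O[Si](CC)(CC)CC)CC[C@](C)(CC=C)C(=NN)C1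
F7 | step 6 | triethyl{[4-allyl-3-iodo-1-isopropyl-4-methylcyclohex-2-en-1-yl]oxy}silane (C6 iodide, C5=C6) | CC(C)[C@]1(O[Si](CC)(CC)CC)CC[C@](C)(CC=C)C(I)=C1
F8 | step 10 | 8,9-dibromo-4α-isopropyl-1β,8-dimethylbicyclo[4.4.0]dec-5-en-4β-ol (trans-dibromide, either anti adduct) | CC(C)[C@]1(O)CC[C@]2(C)CC(Br)C(C)(Br)CC2=C1
F9 | step 10 | cis-fused 8,9-dibromo-4α-isopropyl-1β,8-dimethylbicyclo[4.4.0]decane-4β,5β,6β-triol | CC(C)[C@]1(O)CC[C@]2(C)CC(Br)C(C)(Br)C[C@]2(O)[C@H]1O
F10 | step 16 | 9α-bromo-4α-isopropyl-1β,8α-dimethylbicyclo[5.3.0]decane-4β,6α,8β-triol | CC(C)[C@]1(O)CC[C@]2(C)C[C@H](Br)[C@@](C)(O)C[C@H](O)[C@H]21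
F11 | step 16 | 8β,9β-epoxy-4α-isopropyl-1β,8α-dimethylbicyclo[5.3.0]decane-4β,6α-diol | CC(C)[C@]1(O)CC[C@]2(C)C[C@H]3O[C@@]3(C)C[C@H](O)[C@H]21
F12 | step 16 | 4α-isopropyl-1β,8α-dimethylbicyclo[5.3.0]decane-4β,6α,8β,9α-tetraol | CC(C)[C@]1(O)CC[C@]2(C)C[C@H](O)[C@@](C)(O)C[C@H](O)[C@H]21
F13 | step 16 | 8β,9α-O-isopropylidene derivative of tetraol F12 | CC(C)[C@]1(O)CC[C@]2(C)C[C@@H]3OC(C)(C)O[C@@]3(C)C[C@H](O)[C@H]21
F14 | step 16 | 6α-[4-(benzyloxy)benzoate] of acetonide F13 | CC(C)[C@]1(O)CC[C@]2(C)C[C@@H]3OC(C)(C)O[C@@]3(C)C[C@H](OC(=O)c4ccc(OCc5ccccc5)cc4)[C@H]21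
A1 | alternative 1 | hydroazulene diene with C5=C6 methyl enol ether, C8=C9 olefin and C4 triethylsilyl ether | CC(C)[C@]1(O[Si](CC)(CC)CC)CC[C@]2(C)CC=C(C)CC(OC)=C21
A2 | alternative 1 | pentacarbonyl[methoxy(cyclopentenyl)carbene]chromium carrying ring A | COC(=[Cr](=C=O)(=C=O)(=C=O)(=C=O)=C=O)C1=C(C)CC[C@@]1(O[Si](CC)(CC)CC)C(C)C
A3 | alternative 1 | isoprene | C=CC(C)=C
A4 | alternative 2 | trans-fused hydroazulen-6-one with C4 carbinol and C7=C8 enone | CC(C)[C@]1(O)CC[C@]2(C)CCC(C)=CC(=O)[C@H]21
A5 | alternative 2 | 3,6-dimethylcyclohepta-2,6-dien-1-one | CC1=CC(=O)C=C(C)CC1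
A6 | alternative 2 | 1-isopropylcyclopropan-1-ol | CC(C)C1(O)CC1
A7 | alternative 3 | trans-fused hydroazulen-6-one with C9 triisopropylsilyl enol ether, C8 methyl and C4 triethylsilyl ether | CC(C)[C@]1(O[Si](CC)(CC)CC)CC[C@]2(C)C=C(O[Si](C(C)C)(C(C)C)C(C)C)[C@H](C)CC(=O)[C@H]21
A8 | alternative 3 | acyclic chloromethyl ketone with tethered silyloxydiene | CC(C)[C@@](O[Si](CC)(CC)CC)(CC(=O)CCl)CC/C(C)=C/C(O[Si](C(C)C)(C(C)C)C(C)C)=C/C
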